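**Retrosynthetic overview** (flavan numbering for both units; O(3) is the oxygen of the lower 3-hydroxyl)

1. The last C–C bond is C4(upper)–C8(lower): the 8-cerio derivative of benzylated epiafzelechin adds to the C4 ketone of (2S)-liquiritigenin dibenzyl ether; dehydration gives a 4-aryl-flav-3-ene, and one hydrogenation sets upper C4 (2,4-cis) and removes all benzyl groups.
2. Lower ring C (O1, C2, C3, C4, C4a, C8a) is made by ring contraction: the seven-membered cyclic acetal 7 (O1–C2–O(3)–C3–C4(=O)–C4a–C8a) ionizes at C2–O(3) and C2 moves from O(3) to C3, giving the dihydroflavonol with the C2–C3 bond, ring C and ring B in one operation.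
3. Enabling feature: C2 carries O1 and is bonded to C3, which carries O(3), so with C2 at the aldehyde level O1–C2–O(3) can be closed as an acetal of the ring-B aldehyde; C3 is α to C4, which as a ketone on the phloroglucinol ring A makes C3 an enol nucleophile; the C4 oxygen is removed again in step 5.
4. Lower-unit stereochemistry: the contraction is run racemic; flavan-3-one 13 has a labile C2, and asymmetric hydrogenation with dynamic kinetic resolution sets 2R,3R; upper C2 is bought with (2S)-liquiritigenin.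
5. Ring order: lower ring A (bought) → seven-membered acetal ring → lower ring C by contraction; upper rings A, B and C are bought intact; the inter-unit bond and upper C4 come last.

Key step: step 4

Assumption: (2S)-liquiritigenin is bought enantiopure, and the sense of induction in step 7 is taken from 2-arylcyclohexanones, the mirror-image catalyst being used if it proves opposite.

Step 1
Reactants: 1 2,4,6-trihydroxyacetophenone
Product: 2 1-[2-hydroxy-4,6-bis(benzyloxy)phenyl]ethanone
Conditions: BnBr (2.05 equiv), K2CO3, DMF, 0 °C to rt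
Reagents that add atoms: benzyl bromide, BrCc1ccccc1
Why: Williamson etherification in which the hydroxyl hydrogen-bonded to the ketone is the least nucleophilic, so two equivalents of benzyl bromide should alkylate only the para oxygen and one ortho oxygen, and no stereocentre is formed.

Step 2
Reactants: 2 1-[2-hydroxy-4,6-bis(benzyloxy)phenyl]ethanone
Product: 5 2-hydroxy-1-[2-hydroxy-4,6-bis(benzyloxy)phenyl]ethanone, via bis-silyl enol ether 3 (not isolated), via silyloxy ketone 4 (not isolated)
Conditions: Me3SiOTf, Et3N, CH2Cl2, 0 °C; then mCPBA, CH2Cl2, −20 °C; then 1 M HCl, THF, rt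
Reagents that add atoms: 3-chloroperoxybenzoic acid (mCPBA), OOC(=O)c1cccc(Cl)c1
Why: Rubottom oxidation, in which the enol silane is epoxidized faster than the arene or the ketone, silyl migration gives the α-silyloxy ketone and dilute acid removes both silyl groups; no stereocentre is formed.

Step 3
Reactants: 5 2-hydroxy-1-[2-hydroxy-4,6-bis(benzyloxy)phenyl]ethanone; 6 4-(benzyloxy)benzaldehyde
Product: 7 rac-6,8-bis(benzyloxy)-2-[4-(benzyloxy)phenyl]-4H-1,3-benzodioxepin-5-one
Conditions: PPTS (cat.), benzene, reflux, Dean–Stark trap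
Reagents that add atoms: none
Why: acid-catalysed acetalization driven by removal of water, in which the primary hydroxyl and the phenol close the seven-membered mixed acetal; its single stereocentre (the acetal carbon) is formed racemic and is erased in step 4.

Step 4
Reactants: 7 rac-6,8-bis(benzyloxy)-2-[4-(benzyloxy)phenyl]-4H-1,3-benzodioxepin-5-one
Product: 10 rac-(2R,3R)-5,7-bis(benzyloxy)-2-[4-(benzyloxy)phenyl]-3-hydroxychroman-4-one, via oxocarbenium enol silane 8 (not isolated), via silyl ether 9 (not isolated)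
Conditions: Me3SiOTf (2.2 equiv), i-Pr2NEt (1.2 equiv), CH2Cl2 (0.02 M), −78 to −20 °C; then 1 M HCl, THF, rt
Reagents that add atoms: none
Why: Proposed new method: Me3SiOTf and the amine should convert the aryl ketone into its enol silane and silylate the acetal oxygen O(3), so that the C2–O(3) bond ionizes to the O1-aryl oxocarbenium ion 8, which the enol carbon C3 captures; the acetal carbon thus moves from O(3) to C3 and the seven-membered ring contracts to ring C with O(3) left on C3, the closest known reaction types being the Petasis–Ferrier rearrangement of cyclic enol acetals, the one-pot enol silane formation and Mukaiyama addition to acetals, and the Lewis-acid O-to-C glycoside (Fries-type) rearrangement. Ring C closes in the 6-(enolendo)-exo-trig mode, C3 of the enol attacking the exocyclic C2=O1 carbon. C2 and C3 are formed together and should settle, C3 through the enol, as the 2,3-trans diequatorial racemate, which is acceptable because both centres are reset in step 7. The step needs cleavage of C2–O(3) rather than C2–O1 and bond formation through C3 rather than C4: cleavage at O1 gives only a vinyloxy oxocarbenium ion that cannot cyclize and returns, and attack through C3 places the developing positive charge on C4, where the silyloxy group and ring A stabilize it, and gives a conjugated aryl ketone in a six-membered ring, whereas attack through C4 would give a strained five-membered α-silyloxy aldehyde. The 4-benzyloxyphenyl group stabilizes the cation, and high dilution should suppress intermolecular Friedel–Crafts capture by ring A.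

Step 5
Reactants: 10 rac-(2R,3R)-5,7-bis(benzyloxy)-2-[4-(benzyloxy)phenyl]-3-hydroxychroman-4-one
Product: 12 rac-(2R,3S)-5,7-bis(benzyloxy)-2-[4-(benzyloxy)phenyl]chroman-3-ol, via flavan-3,4-diol 11 (not isolated)
Conditions: NaBH4, THF/MeOH, 0 °C; then Et3SiH (10 equiv), CF3CO2H, CH2Cl2, −20 °C
Reagents that add atoms: none
Why: hydride reduction of the ketone followed by ionic hydrogenation (SN1 reduction by a silane) of the C4 alcohol through the benzylic cation stabilized by O5, O7 and O1; the new C4 centre is removed at once, and the configuration of the racemate at C2 and C3 does not matter because steps 6 and 7 reset it.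

Step 6
Reactants: 12 rac-(2R,3S)-5,7-bis(benzyloxy)-2-[4-(benzyloxy)phenyl]chroman-3-ol
Product: 13 rac-5,7-bis(benzyloxy)-2-[4-(benzyloxy)phenyl]chroman-3-one
Conditions: Dess–Martin periodinane, CH2Cl2, rt
Reagents that add atoms: none
Why: Dess–Martin oxidation of the secondary alcohol under neutral conditions, as used for benzylated catechins; C3 becomes a carbonyl and C2 becomes enolizable.

Step 7
Reactants: 13 rac-5,7-bis(benzyloxy)-2-[4-(benzyloxy)phenyl]chroman-3-one
Product: 14 (2R,3R)-5,7-bis(benzyloxy)-2-[4-(benzyloxy)phenyl]chroman-3-ol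
Conditions: H2 (50 atm), RuCl2[(R)-Xyl-SDP][(S,S)-DPEN] (0.5 mol %), t-BuOK (10 mol %), i-PrOH/THF, rt
Reagents that add atoms: none
Why: Noyori-type asymmetric hydrogenation with dynamic kinetic resolution, as known for 2-aryl- and 2-aryloxycyclohexanones: the base should racemize C2 through the enolate faster than reduction, and the chiral ruthenium hydride should reduce the (2R) ketone preferentially with hydride delivered anti to the 2-aryl group, so that C2 (R) is set by the catalyst and C3 (R, cis) by the substrate.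

Step 8
Reactants: 14 (2R,3R)-5,7-bis(benzyloxy)-2-[4-(benzyloxy)phenyl]chroman-3-ol
Product: 15 (2R,3R)-5,7-bis(benzyloxy)-2-[4-(benzyloxy)phenyl]-8-bromochroman-3-ol
Conditions: NBS (1.0 equiv), CH2Cl2, −40 to 0 °C
Reagents that add atoms: N-bromosuccinimide, O=C1CCC(=O)N1Br
Why: electrophilic aromatic bromination; in 5,7-di-O-benzyl flavan-3-ols C8, which lies between O1 and O7, is brominated in preference to C6, as established for benzylated catechin and epicatechin.

Step 9
Reactants: 15 (2R,3R)-5,7-bis(benzyloxy)-2-[4-(benzyloxy)phenyl]-8-bromochroman-3-ol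
Product: 16 (2R,3R)-3,5,7-tris(benzyloxy)-2-[4-(benzyloxy)phenyl]-8-bromochromane
Conditions: NaH, BnBr, Bu4NI (cat.), DMF, 0 °C to rt
Reagents that add atoms: benzyl bromide, BrCc1ccccc1
Why: Williamson etherification of the C3 alkoxide gives an ether that survives the organometallic step and leaves with the other benzyl groups at the end; no stereocentre is touched.

Step 10
Reactants: 17 (2S)-liquiritigenin
Product: 18 (2S)-7-(benzyloxy)-2-[4-(benzyloxy)phenyl]chroman-4-one
Conditions: BnOH (2.4 equiv), PPh3, DIAD, THF, 0 °C to rt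
Reagents that add atoms: benzyl alcohol, OCc1ccccc1
Why: Mitsunobu alkylation of both phenols under nearly neutral conditions, which avoids the base-induced ring opening to the chalcone that would racemize C2.

Step 11
Reactants: 16 (2R,3R)-3,5,7-tris(benzyloxy)-2-[4-(benzyloxy)phenyl]-8-bromochromane; 18 (2S)-7-(benzyloxy)-2-[4-(benzyloxy)phenyl]chroman-4-one
Product: 22 (2S)-7-(benzyloxy)-2-[4-(benzyloxy)phenyl]-4-[(2R,3R)-3,5,7-tris(benzyloxy)-2-(4-(benzyloxy)phenyl)chroman-8-yl]-2H-chromene, via aryllithium 19 (not isolated), via arylcerium dichloride 20 (not isolated), via tertiary carbinol 21 (not isolated)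
Conditions: n-BuLi, THF, −78 °C; CeCl3, −78 °C; then 18, −78 to −40 °C; then p-TsOH·H2O (cat.), CH2Cl2, rt
Reagents that add atoms: none
Why: bromine–lithium exchange, transmetalation to the weakly basic organocerium reagent, which should add to the C4 ketone instead of enolizing it, and acid-catalysed E1 dehydration of the doubly benzylic tertiary alcohol; the carbinol centre at C4 is lost on dehydration and C2 of both units is untouched.

Step 12
Reactants: 22 (2S)-7-(benzyloxy)-2-[4-(benzyloxy)phenyl]-4-[(2R,3R)-3,5,7-tris(benzyloxy)-2-(4-(benzyloxy)phenyl)chroman-8-yl]-2H-chromene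
Product: 23 (2R,3R)-8-[(2S,4S)-7-hydroxy-2-(4-hydroxyphenyl)chroman-4-yl]-2-(4-hydroxyphenyl)chromane-3,5,7-triol
Conditions: H2 (1–3 atm), Pd(OH)2/C, THF/MeOH, rt
Reagents that add atoms: none
Why: heterogeneous catalytic hydrogenation and hydrogenolysis, in which hydrogen should add to the C3=C4 bond from the face opposite to the C2 aryl group, placing the C4 aryl group cis to it (4S), while the six benzyl ethers are cleaved in the same operation.

**Compound list**

1 | 2,4,6-trihydroxyacetophenone | CC(=O)c1c(O)cc(O)cc1O | starting material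
2 | 1-[2-hydroxy-4,6-bis(benzyloxy)phenyl]ethanone | CC(=O)c1c(O)cc(OCc2ccccc2)cc1OCc1ccccc1 | intermediate
3 | bis-silyl enol ether of 2 | C=C(O[Si](C)(C)C)c1c(O[Si](C)(C)C)cc(OCc2ccccc2)cc1OCc1ccccc1 | intermediate
4 | α-silyloxy ketone aryl silyl ether | C[Si](C)(C)OCC(=O)c1c(O[Si](C)(C)C)cc(OCc2ccccc2)cc1OCc1ccccc1 | intermediate
5 | 2-hydroxy-1-[2-hydroxy-4,6-bis(benzyloxy)phenyl]ethanone | OCC(=O)c1c(O)cc(OCc2ccccc2)cc1OCc1ccccc1 | intermediate
6 | 4-(benzyloxy)benzaldehyde | O=Cc1ccc(OCc2ccccc2)cc1 | starting material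
7 | rac-6,8-bis(benzyloxy)-2-[4-(benzyloxy)phenyl]-4H-1,3-benzodioxepin-5-one | O=C1COC(c2ccc(OCc3ccccc3)cc2)Oc2cc(OCc3ccccc3)cc(OCc3ccccc3)c21 | intermediate
8 | ring-opened O1-aryl oxocarbenium ion with enediol bis-silyl ether, triflate salt | C[Si](C)(C)OC=C(O[Si](C)(C)C)c1c(OCc2ccccc2)cc(OCc2ccccc2)cc1[O+]=Cc1ccc(OCc2ccccc2)cc1.[O-]S(=O)(=O)C(F)(F)F | intermediate
9 | rac-(2R,3R)-3-O-trimethylsilyl ether of 10 (one enantiomer drawn) | c1c(OCc5ccccc5)cc(OCc5ccccc5)c2c1O[C@H](c1ccc(OCc5ccccc5)cc1)[C@@H](O[Si](C)(C)C)C2=O | intermediate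
10 | rac-(2R,3R)-5,7-bis(benzyloxy)-2-[4-(benzyloxy)phenyl]-3-hydroxychroman-4-one (2,3-trans, one enantiomer drawn) | c1c(OCc5ccccc5)cc(OCc5ccccc5)c2c1O[C@H](c1ccc(OCc5ccccc5)cc1)[C@@H](O)C2=O | intermediate
11 | rac-2,3-trans-5,7-bis(benzyloxy)-2-[4-(benzyloxy)phenyl]chromane-3,4-diol (C4 epimers, one enantiomer drawn) | c1c(OCc5ccccc5)cc(OCc5ccccc5)c2c1O[C@H](c1ccc(OCc5ccccc5)cc1)[C@@H](O)C2O | intermediate
12 | rac-(2R,3S)-5,7-bis(benzyloxy)-2-[4-(benzyloxy)phenyl]chroman-3-ol (2,3-trans, one enantiomer drawn) | c1c(OCc5ccccc5)cc(OCc5ccccc5)c2c1O[C@H](c1ccc(OCc5ccccc5)cc1)[C@@H](O)C2 | intermediate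
13 | rac-5,7-bis(benzyloxy)-2-[4-(benzyloxy)phenyl]chroman-3-one | c1c(OCc5ccccc5)cc(OCc5ccccc5)c2c1OC(c1ccc(OCc5ccccc5)cc1)C(=O)C2 | intermediate
14 | (2R,3R)-5,7-bis(benzyloxy)-2-[4-(benzyloxy)phenyl]chroman-3-ol | c1c(OCc5ccccc5)cc(OCc5ccccc5)c2c1O[C@H](c1ccc(OCc5ccccc5)cc1)[C@H](O)C2 | intermediate
15 | (2R,3R)-5,7-bis(benzyloxy)-2-[4-(benzyloxy)phenyl]-8-bromochroman-3-ol | Brc1c(OCc5ccccc5)cc(OCc5ccccc5)c2c1O[C@H](c1ccc(OCc5ccccc5)cc1)[C@H](O)C2 | intermediate
16 | (2R,3R)-3,5,7-tris(benzyloxy)-2-[4-(benzyloxy)phenyl]-8-bromochromane | Brc1c(OCc5ccccc5)cc(OCc5ccccc5)c2c1O[C@H](c1ccc(OCc5ccccc5)cc1)[C@H](OCc5ccccc5)C2 | intermediate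
17 | (2S)-liquiritigenin, (2S)-7-hydroxy-2-(4-hydroxyphenyl)chroman-4-one | Oc1ccc([C@@H]2CC(=O)c3ccc(O)cc3O2)cc1 | starting material
18 | (2S)-7-(benzyloxy)-2-[4-(benzyloxy)phenyl]chroman-4-one | O(Cc5ccccc5)c1ccc([C@@H]2CC(=O)c3ccc(OCc5ccccc5)cc3O2)cc1 | intermediate
19 | 8-lithio derivative of 16 | [Li]c1c(OCc5ccccc5)cc(OCc5ccccc5)c2c1O[C@H](c1ccc(OCc5ccccc5)cc1)[C@H](OCc5ccccc5)C2 | intermediate
20 | 8-(dichlorocerio) derivative of 16 | Cl[Ce](Cl)c1c(OCc5ccccc5)cc(OCc5ccccc5)c2c1O[C@H](c1ccc(OCc5ccccc5)cc1)[C@H](OCc5ccccc5)C2 | intermediate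
21 | (2S)-4-aryl-flavan-4-ol from 20 and 18 (C4 epimers) | O(Cc5ccccc5)c1ccc([C@@H]2CC(O)(c3c(OCc5ccccc5)cc(OCc5ccccc5)c4c3O[C@H](c3ccc(OCc5ccccc5)cc3)[C@H](OCc5ccccc5)C4)c3ccc(OCc5ccccc5)cc3O2)cc1 | intermediate
22 | (2S)-7-(benzyloxy)-2-[4-(benzyloxy)phenyl]-4-[(2R,3R)-3,5,7-tris(benzyloxy)-2-(4-(benzyloxy)phenyl)chroman-8-yl]-2H-chromene | O(Cc5ccccc5)c1ccc([C@@H]2C=C(c3c(OCc5ccccc5)cc(OCc5ccccc5)c4c3O[C@H](c3ccc(OCc5ccccc5)cc3)[C@H](OCc5ccccc5)C4)c3ccc(OCc5ccccc5)cc3O2)cc1 | intermediate
23 | (2R,3R)-8-[(2S,4S)-7-hydroxy-2-(4-hydroxyphenyl)chroman-4-yl]-2-(4-hydroxyphenyl)chromane-3,5,7-triol | Oc1ccc([C@@H]2C[C@H](c3c(O)cc(O)c4c3O[C@H](c3ccc(O)cc3)[C@H](O)C4)c3ccc(O)cc3O2)cc1 | target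

**Step count and risks**

Total steps: 12. Longest linear sequence: 11 steps (steps 1 to 9, 11 and 12).

Steps most likely to fail:

Step 4. The acetal may ionize mainly at the C2–O1 bond and lose the aldehyde, the oxocarbenium ion may be captured intermolecularly by ring A, or the C–C bond may form through the ketone carbon. The fallback uses known chemistry and gives up the acetal tether. It sets out from 2: MOMCl and i-Pr2NEt give 1-[2-(methoxymethoxy)-4,6-bis(benzyloxy)phenyl]ethanone F1. Claisen–Schmidt condensation with 6 (KOH, EtOH) gives the (E)-chalcone F2. Weitz–Scheffer epoxidation (H2O2, NaOH, MeOH/THF) gives the racemic trans-epoxy ketone F3. HCl in MeOH at 50 °C removes the MOM group and lets the phenol open the epoxide at the benzylic carbon (6-endo), which returns to the route at 10.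

Step 7. Racemization of C2 may be slower than reduction, or facial discrimination at this ketone without an aryl group on the carbonyl may be poor, so that the trans alcohol or material of low enantiomeric purity forms. The fallback replaces asymmetric catalysis by substrate-controlled reduction and classical resolution. It sets out from 13: LiBH(s-Bu)3 (L-Selectride) in THF at −78 °C should give the racemic cis alcohol, racemic 5,7-bis(benzyloxy)-2-[4-(benzyloxy)phenyl]chroman-3-ol F4, as known for the ketone from benzylated catechin. Esterification with (S)-2-methoxy-2-phenylacetic acid (DCC, DMAP) and separation of the diastereomers gives the (2R,3R) ester F5. K2CO3 in MeOH cleaves it, which returns to the route at 14.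

Step 11. The flavanone may be enolized with ring opening to the chalcone and loss of the C2 configuration, or the hindered nucleophile may fail to add. The fallback replaces carbonyl addition by cross-coupling. It sets out from 16 and 18: bromine–lithium exchange on 16 and quenching with 2-isopropoxy-4,4,5,5-tetramethyl-1,3,2-dioxaborolane give the C8 pinacol boronate F6. Tf2O with 2,6-di-tert-butyl-4-methylpyridine converts 18 into the enol triflate, (2S)-7-(benzyloxy)-2-[4-(benzyloxy)phenyl]-2H-chromen-4-yl trifluoromethanesulfonate F7. Suzuki–Miyaura coupling of F6 and F7 (Pd(OAc)2, SPhos, K3PO4, toluene/H2O, 80 °C) returns to the route at 22.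

Further compounds
F1 | step 4 | 1-[2-(methoxymethoxy)-4,6-bis(benzyloxy)phenyl]ethanone | CC(=O)c1c(OCOC)cc(OCc2ccccc2)cc1OCc1ccccc1
F2 | step 4 | (E)-1-[2-(methoxymethoxy)-4,6-bis(benzyloxy)phenyl]-3-[4-(benzyloxy)phenyl]prop-2-en-1-one | COCOc1cc(OCc2ccccc2)cc(OCc2ccccc2)c1C(=O)/C=C/c1ccc(OCc2ccccc2)cc1
F3 | step 4 | racemic trans-epoxide of F2 (one enantiomer drawn) | COCOc1cc(OCc2ccccc2)cc(OCc2ccccc2)c1C(=O)[C@@H]1O[C@H]1c1ccc(OCc2ccccc2)cc1
F4 | step 7 | racemic cis-5,7-bis(benzyloxy)-2-[4-(benzyloxy)phenyl]chroman-3-ol (both enantiomers written) | c1c(OCc5ccccc5)cc(OCc5ccccc5)c2c1O[C@H](c1ccc(OCc5ccccc5)cc1)[C@H](O)C2.c1c(OCc5ccccc5)cc(OCc5ccccc5)c2c1O[C@@H](c1ccc(OCc5ccccc5)cc1)[C@@H](O)C2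
F5 | step 7 | (2R,3R)-5,7-bis(benzyloxy)-2-[4-(benzyloxy)phenyl]chroman-3-yl (S)-2-methoxy-2-phenylacetate | c1c(OCc5ccccc5)cc(OCc5ccccc5)c2c1O[C@H](c1ccc(OCc5ccccc5)cc1)[C@H](OC(=O)[C@@H](OC)c1ccccc1)C2
F6 | step 11 | (2R,3R)-3,5,7-tris(benzyloxy)-2-[4-(benzyloxy)phenyl]-8-(4,4,5,5-tetramethyl-1,3,2-dioxaborolan-2-yl)chromane | CC1(C)OB(OC1(C)C)c1c(OCc5ccccc5)cc(OCc5ccccc5)c2c1O[C@H](c1ccc(OCc5ccccc5)cc1)[C@H](OCc5ccccc5)C2
F7 | step 11 | (2S)-7-(benzyloxy)-2-[4-(benzyloxy)phenyl]-2H-chromen-4-yl trifluoromethanesulfonate | O(Cc5ccccc5)c1ccc([C@@H]2C=C(OS(=O)(=O)C(F)(F)F)c3ccc(OCc5ccccc5)cc3O2)cc1
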